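**Retrosynthetic overview** (germacrane numbering: ring C1–C10, oxiranes C1–C10 and C4–C5, lactone O on C6, C12 = lactone C=O, C13 = CH2OAc, ester O on C8)
1. Feature: C1 and C6 both carry oxygen and sit 1,6 across the ten-membered ring, with C10 next to C1. A decalin with a C1–C6 fusion epoxide beside a C10 ketone is therefore the retron of C6=O plus a C10≡C1 alkyne, and a ten-membered cycloalkyne can only give the Z-olefin and cis-oxirane.
2. Target ⇐ C8 acylation and C8–OH-directed C1=C10 epoxidation ⇐ butenolide from the C6 ketone (C7 aldol with an acetoxypyruvate, E1cB, chelation-controlled C6 reduction, lactonization).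
3. Z-C1=C10(Me) ⇐ vinyl iodide ⇐ C8–O–Si-tethered syn-hydrosilylation of C10≡C1; C8–OH ⇐ copper–boryl addition to the C7=C8 enone.
4. Cyclodecynone ⇐ Eschenmoser–Tanabe fragmentation of the syn-bis-epoxy decalone ⇐ OH-directed 1O2 [4+2] and Co(II) rearrangement of a dienol made from 6-methyl-1-tetralone (Birch, conjugation, CBS).
5. Ring order: decalin (bought) → two oxiranes (step 6) → ten-membered ring (step 8) → butenolide (step 18) → C1–C10 oxirane (step 20).

Key step: step 8

Remark on numbering: germacrane numbers are used throughout; naphthalene C1/C2/C3/C4/C4a/C5/C6/C7/C8/C8a = germacrane C10/C9/C8/C7/C6/C5/C4/C3/C2/C1.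
Step 10 is written for the Josiphos enantiomer whose copper–boryl complex adds to the Re face of C8 in enone 14.

**Step 1**
Reactants: 1 6-methyl-1-tetralone
Product: 2 rac-6-methyl-1,2,3,4-tetrahydronaphthalen-1-ol
Conditions: NaBH4, MeOH, 0 °C
Reagents that add atoms: none
Why: Borohydride 1,2-reduction of the aryl ketone; the carbinol centre is racemic, is erased in step 3, and only carries the oxygen through the Birch reduction.

**Step 2**
Reactants: 2 rac-6-methyl-1,2,3,4-tetrahydronaphthalen-1-ol
Product: 3 rac-6-methyl-1,2,3,4,5,8-hexahydronaphthalen-1-ol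
Conditions: n-BuLi (1.0 equiv), THF, −78 °C; then Li, NH3(l), t-BuOH, −78 → −33 °C; NH4Cl
Reagents that add atoms: none
Why: Birch reduction, in which the lithium alkoxide resists benzylic hydrogenolysis and the three ring alkyl groups leave only the unsubstituted para pair C2/C5 to be protonated, giving the C1=C6/C3=C4 diene.

**Step 3**
Reactants: 3 rac-6-methyl-1,2,3,4,5,8-hexahydronaphthalen-1-ol
Product: 5 6-methyl-3,4,7,8-tetrahydronaphthalen-1(2H)-one, via 6-methyl-3,4,5,8-tetrahydronaphthalen-1(2H)-one 4 (not isolated)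
Conditions: Dess–Martin periodinane, NaHCO3, CH2Cl2, 0 °C; aqueous work-up; then DBU (0.2 equiv), THF, rt, under argon
Reagents that add atoms: none
Why: Dess–Martin oxidation of the allylic alcohol, then base-catalysed conjugation through the C5 trienolate (C5–H is γ to C10=O and doubly allylic) with reprotonation at C3 to the fully conjugated C10(=O)–C1=C6–C5=C4(Me) dienone, the single thermodynamic sink, which is why the diene is conjugated as the ketone and not as the dienol.

**Step 4**
Reactants: 5 6-methyl-3,4,7,8-tetrahydronaphthalen-1(2H)-one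
Product: 6 (S)-6-methyl-1,2,3,4,7,8-hexahydronaphthalen-1-ol
Conditions: (R)-Me-CBS (0.2 equiv), catecholborane, toluene, −78 °C
Reagents that add atoms: none
Why: Corey–Bakshi–Shibata 1,2-reduction, in which the alkene carbon C1 acts as the large group and C9H2 as the small one, so the (R)-oxazaborolidine should give the (S)-carbinol at C10.

**Step 5**
Reactants: 6 (S)-6-methyl-1,2,3,4,7,8-hexahydronaphthalen-1-ol
Product: 7 (1S)-6,8a-epidioxy-6-methyl-1,2,3,4,6,7,8,8a-octahydronaphthalen-1-ol, O–O bridge (C1 to C4) on the face of the OH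
Conditions: O2, tetraphenylporphyrin (cat.), hν (visible), CCl4/CH2Cl2, −20 °C
Reagents that add atoms: oxygen (as singlet oxygen), O=O
Why: [4+2] cycloaddition of singlet oxygen to the homoannular C1=C6–C5=C4 diene (ascaridole type), directed by hydrogen bonding to the C10–OH, which allylic strain against the C2 methylene holds pseudoaxial over the diene terminus, so both new C–O bonds (C1, C4) form syn to OH.

**Step 6**
Reactants: 7 the endoperoxide
Product: 8 (1S)-4a,8a:5,6-diepoxy-6-methyldecahydronaphthalen-1-ol, both oxiranes syn to each other and to OH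
Conditions: Co(TPP) (5 mol %), CH2Cl2, −10 °C → rt
Reagents that add atoms: none
Why: Cobalt(II)-mediated O–O homolysis and addition of each oxygen radical to the adjacent carbon of the C5=C6 bond on the same face (endoperoxide-to-syn-bis-epoxide rearrangement), with no Kornblum–DeLaMare path because both bridgeheads are quaternary; C1, C6, C5 inherit the face of the peroxide.

**Step 7**
Reactants: 8 the bis-epoxy alcohol
Product: 9 syn-4a,8a:5,6-diepoxy-6-methyloctahydronaphthalen-1(2H)-one (syn-bis-epoxy decalone; C4, C5 as in the target)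
Conditions: Dess–Martin periodinane, NaHCO3, CH2Cl2, 0 °C → rt
Reagents that add atoms: none
Why: Dess–Martin oxidation of the secondary alcohol under buffered, non-acidic conditions that leave both oxiranes intact; the directing carbinol centre has done its work and is removed.

**Step 8 (key step)**
Reactants: 9 syn-bis-epoxy decalone; 10 p-toluenesulfonyl hydrazide
Product: 12 (2S,3S)-2,3-epoxy-3-methylcyclodec-6-yn-1-one, via tosylhydrazone of 9 11 (not isolated)
Conditions: TsNHNH2 (1.0 equiv), AcOH/CH2Cl2 (1:1), −18 °C, then rt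
Reagents that add atoms: none
Why: Condensation at C10 gives tosylhydrazone 11, which opens the only α,β-oxirane (C1–O) to a C6 alkoxide and a C10=C1 azoalkene; Grob-type collapse then forms C6=O, breaks the C1–C6 fusion bond and expels N2 and p-toluenesulfinate as the C10≡C1 triple bond forms (Eschenmoser–Tanabe fragmentation, as in 9,10-epoxy-1-decalone to cyclodec-5-ynone). The ten-membered ring is not closed by bond formation but released from the decalin by cleavage of the bond shared by the two six-membered rings, so no medium-ring cyclization entropy is paid. No stereocenter is made: C1 and C6 lose theirs and the cis C4–C5 oxirane is carried unchanged. The step needs the fusion oxirane and not the C4–C5 oxirane to open: only C1–O is α to the hydrazone carbon and its C1–C6 bond is aligned with the departing diazene, while the C4–C5 oxirane is γ,δ and, being syn to the C6 alkoxide on the six-membered ring, cannot suffer Payne-type backside attack. One equivalent of hydrazide is consumed as hydrazone at −18 °C before fragmentation begins, so the new α,β-epoxy ketone 12 meets no reagent for a second fragmentation.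

**Step 9**
Reactants: 12 the epoxy cyclodecynone
Product: 14 (2Z,9S,10S)-9,10-epoxy-9-methylcyclodec-2-en-5-yn-1-one (C7=C8 enone), via the C7 phenylselanyl ketone 13 (not isolated)
Conditions: LDA, THF, −78 °C; PhSeCl, −78 °C; then 30% H2O2, pyridine, CH2Cl2, 0 °C → rt
Reagents that add atoms: phenylselenyl chloride, Cl[Se]c1ccccc1 (selenium in 13 only)
Why: Enolization is possible only at C7 (C5 is an oxirane CH), and α-selenenylation followed by selenoxide syn-elimination gives the enone, Z because a ring holding the linear C9–C10≡C1–C2 unit cannot hold an E-olefin.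

**Step 10**
Reactants: 14 the enynone
Product: 16 (3R,9S,10S)-9,10-epoxy-3-hydroxy-9-methylcyclodec-5-yn-1-one (C8–OH, 8R), via the C8 pinacolboronate 15 (not isolated)
Conditions: B2pin2, CuCl (5 mol %), NaOt-Bu (10 mol %), Josiphos (5 mol %, of the handedness required for 8R), MeOH (2 equiv), THF, 0 °C → rt; then NaBO3·4H2O, THF/H2O, rt
Reagents that add atoms: bis(pinacolato)diboron, CC1(C)OB(OC1(C)C)B1OC(C)(C)C(C)(C)O1 (boron in 15); sodium perborate, [Na+].[O-]OB=O (oxygen in 16)
Why: Copper(I)–boryl conjugate addition to the enone, faster than borylcupration of the unactivated alkyne, sets C8 under ligand control (boron to the Re face gives 8R), and C–B oxidation proceeds with retention.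

**Step 11**
Reactants: 16 the β-hydroxy ketone
Product: 18 cyclic siloxane (C8–O–SiMe2–C10 oxasilolane, C10=C1 with Si and H cis), via the C8 dimethylsilyl ether 17 (not isolated)
Conditions: (HMe2Si)2NH, neat, rt → 50 °C, evaporate; then Karstedt catalyst (Pt(dvds), 0.5 mol %), THF, rt
Reagents that add atoms: 1,1,3,3-tetramethyldisilazane, C[SiH](C)N[SiH](C)C
Why: Platinum-catalysed intramolecular hydrosilylation of a homopropargylic silyl ether is 5-exo-dig and syn, so the tether from C8–O puts silicon on C10 and hydrogen on C1 from the same side, which in the ring means C9 and C2 cis.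

**Step 12**
Reactants: 18 the cyclic siloxane
Product: 19 C10 vinyl iodide with free C8–OH (ring-cis C1=C10)
Conditions: N-iodosuccinimide, 2,6-lutidine, (CF3)2CHOH, 0 °C; aq. NaHCO3/Na2S2O3
Reagents that add atoms: N-iodosuccinimide, O=C1CCC(=O)N1I
Why: Ipso-iododesilylation of the alkenylsilane proceeds with retention of olefin geometry, and the residual Si–O bond is hydrolysed on work-up; lutidine buffers the medium for the oxirane.

**Step 13**
Reactants: 19 the iodo alcohol
Product: 20 C8 triethylsilyl ether of 19
Conditions: Et3SiCl, imidazole, CH2Cl2, 0 °C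
Reagents that add atoms: chlorotriethylsilane, CC[Si](Cl)(CC)CC
Why: Standard silylation; the ether blocks retro-aldol and lactonization toward C8 in the steps that follow and is removable without acid strong enough to open the oxiranes.

**Step 14**
Reactants: 20 the silyl-protected vinyl iodide
Product: 21 (Z)-C1=C10 trisubstituted olefin (C10–CH3), C6 ketone, C8–OTES
Conditions: MeZnCl, Pd(PPh3)4 (5 mol %), THF, rt
Reagents that add atoms: methylzinc chloride, C[Zn]Cl
Why: Negishi coupling replaces iodine by methyl with retention of geometry, and the organozinc does not add to the ketone or the oxirane.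

**Step 15**
Reactants: 22 ethyl bromopyruvate
Product: 23 ethyl 3-acetoxy-2-oxopropanoate
Conditions: KOAc, acetone, rt
Reagents that add atoms: potassium acetate, [K+].CC(=O)[O-]
Why: SN2 displacement of the activated α-bromo ketone by acetate; the C13 acetate of the target is carried from here.

**Step 16**
Reactants: 21 the ketone; 23 ethyl 3-acetoxy-2-oxopropanoate
Product: 25 C7 aldol adduct as its tertiary acetate [C7–C11(OAc)(CH2OAc)CO2Et; C7/C11 epimers], via the lithium aldolate 24 (not isolated)
Conditions: LDA (1.1 equiv), THF, −78 °C; 23, −78 °C; Ac2O, −78 → −20 °C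
Reagents that add atoms: acetic anhydride, CC(=O)OC(C)=O
Why: The kinetic lithium enolate (C7 is the only enolizable site; β-siloxide loss is slow at −78 °C) adds to the ketone carbonyl of the α-keto ester in an aldol reaction and the alkoxide is acetylated in situ; the C7 and C11 centres are uncontrolled and are removed in step 17.

**Step 17**
Reactants: 25 the β-acetoxy ketone
Product: 26 (Z)-alkylidene keto ester (C7=C11, CO2Et cis to C6=O, CH2OAc cis to C8)
Conditions: LiHMDS (1.0 equiv), THF, −78 → −40 °C; AcOH quench at −78 °C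
Reagents that add atoms: none
Why: E1cB elimination from the C7 lithium enolate expels the tertiary acetate (a far better leaving group than the C8 silyl ether), with the ester carbonyl chelated to the enolate lithium so that CO2Et ends cis to C6; exactly one equivalent of base leaves none to deprotonate C8–H of the product.

**Step 18**
Reactants: 26 the alkylidene keto ester
Product: 28 butenolide (7(11)-en-12,6-olide; 6R; C13–OAc; C8–OTES; Z-C1=C10), via the C6 hydroxy ester 27 (not isolated)
Conditions: Zn(BH4)2, Et2O, −30 → 0 °C; then PPTS (cat.), CH2Cl2, rt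
Reagents that add atoms: none
Why: Chelation-controlled 1,2-reduction of the α,β-epoxy ketone: zinc bridges C6=O and the oxirane oxygen and hydride enters from the face away from C4, giving the 5,6-erythro alcohol (6R), and the E-γ-hydroxy enoate then lactonizes.

**Step 19**
Reactants: 28 the silyl-protected butenolide
Product: 29 C8 alcohol of the butenolide
Conditions: HF·pyridine, pyridine, THF, 0 °C
Reagents that add atoms: none
Why: Buffered fluoride cleavage of the triethylsilyl ether; the lactone carbonyl is trans to C8 across C7=C11, so the free hydroxyl cannot translactonize.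

**Step 20**
Reactants: 29 the C8 alcohol
Product: 30 1,10:4,5-bis-epoxy C8 alcohol (1R,10S)
Conditions: VO(acac)2 (5 mol %), t-BuOOH (decane), CH2Cl2, 0 °C → rt
Reagents that add atoms: tert-butyl hydroperoxide, CC(C)(C)OO
Why: Vanadium-catalysed hydroxyl-directed epoxidation: the vanadate of the homoallylic C8–OH delivers oxygen to the C1=C10 face on the side of the C8–O bond (oxirane and C8–O cis on the ring, as in the target), and the electron-poor butenolide alkene does not react.

**Step 21**
Reactants: 30 the bis-epoxy alcohol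
Product: 31 target, (1R,4S,5R,6R,8R,10S)-13-acetoxy-1,10:4,5-diepoxy-8-(methacryloyloxy)germacr-7(11)-en-12,6-olide
Conditions: methacrylic anhydride, Et3N, DMAP (cat.), CH2Cl2, 0 °C → rt
Reagents that add atoms: methacrylic anhydride, CC(=C)C(=O)OC(=O)C(C)=C
Why: DMAP-catalysed acylation of the secondary alcohol under mild base that should not epimerize C6 or move the C13 acetate.

**Compound list**
1 | 6-methyl-1-tetralone | Cc1ccc2c(c1)CCCC2=O | starting material
2 | rac-6-methyl-1,2,3,4-tetrahydronaphthalen-1-ol | Cc1ccc2c(c1)CCCC2O | intermediate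
3 | rac-6-methyl-1,2,3,4,5,8-hexahydronaphthalen-1-ol | CC1=CCC2=C(C1)CCCC2O | intermediate
4 | 6-methyl-3,4,5,8-tetrahydronaphthalen-1(2H)-one | CC1=CCC2=C(C1)CCCC2=O | intermediate (not isolated)
5 | 6-methyl-3,4,7,8-tetrahydronaphthalen-1(2H)-one | CC1=CC2=C(CC1)C(=O)CCC2 | intermediate
6 | (S)-6-methyl-1,2,3,4,7,8-hexahydronaphthalen-1-ol | O[C@H]1CCCC2=C1CCC(C)=C2 | intermediate
7 | (1S)-6,8a-epidioxy-6-methyl-1,2,3,4,6,7,8,8a-octahydronaphthalen-1-ol, O–O syn to OH | O[C@H]1CCCC2=C[C@@]3(C)OO[C@@]12CC3 | intermediate
8 | (1S)-4a,8a:5,6-diepoxy-6-methyldecahydronaphthalen-1-ol, oxiranes syn to each other and to OH | O[C@H]1CCC[C@@]23O[C@@]12CC[C@]1(C)O[C@@H]13 | intermediate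
9 | syn-4a,8a:5,6-diepoxy-6-methyloctahydronaphthalen-1(2H)-one | O=C1CCC[C@@]23O[C@@]12CC[C@]1(C)O[C@@H]13 | intermediate
10 | p-toluenesulfonyl hydrazide | Cc1ccc(cc1)S(=O)(=O)NN | starting material
11 | tosylhydrazone of 9 (N–N anti to the quaternary C1) | Cc1ccc(cc1)S(=O)(=O)N/N=C1\CCC[C@@]23O[C@@]12CC[C@]1(C)O[C@@H]13 | intermediate (not isolated)
12 | (2S,3S)-2,3-epoxy-3-methylcyclodec-6-yn-1-one | O=C1CCCC#CCC[C@]2(C)O[C@@H]21 | intermediate
13 | C7 phenylselanyl derivative of 12 (C7 epimers) | O=C1C([Se]c3ccccc3)CCC#CCC[C@]2(C)O[C@@H]21 | intermediate (not isolated)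
14 | (2Z,9S,10S)-9,10-epoxy-9-methylcyclodec-2-en-5-yn-1-one | O=C1/C=C\CC#CCC[C@]2(C)O[C@@H]21 | intermediate
15 | C8 pinacolboronate (C8 as in 16) | O=C1C[C@H](B3OC(C)(C)C(C)(C)O3)CC#CCC[C@]2(C)O[C@@H]21 | intermediate (not isolated)
16 | (3R,9S,10S)-9,10-epoxy-3-hydroxy-9-methylcyclodec-5-yn-1-one | O=C1C[C@H](O)CC#CCC[C@]2(C)O[C@@H]21 | intermediate
17 | C8 dimethylsilyl ether of 16 | O=C1C[C@H](O[SiH](C)C)CC#CCC[C@]2(C)O[C@@H]21 | intermediate (not isolated)
18 | cyclic siloxane, C8–O–SiMe2–C10, ring-cis C10=C1 | O=C1C[C@H]2C\C(=C/CC[C@]3(C)O[C@@H]31)[Si](C)(C)O2 | intermediate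
19 | C10 iodide, ring-cis C1=C10, C8–OH, C6 ketone, 4,5-oxirane | O=C1C[C@H](O)C\C(I)=C/CC[C@]2(C)O[C@@H]21 | intermediate
20 | C8 triethylsilyl ether of 19 | O=C1C[C@H](O[Si](CC)(CC)CC)C\C(I)=C/CC[C@]2(C)O[C@@H]21 | intermediate
21 | (Z)-C1=C10 methyl olefin, C8–OTES, C6 ketone, 4,5-oxirane | O=C1C[C@H](O[Si](CC)(CC)CC)C\C(C)=C/CC[C@]2(C)O[C@@H]21 | intermediate
22 | ethyl bromopyruvate | CCOC(=O)C(=O)CBr | starting material
23 | ethyl 3-acetoxy-2-oxopropanoate | CCOC(=O)C(=O)COC(C)=O | intermediate
24 | lithium aldolate at C11 (C7/C11 epimers) | [Li+].O=C1C(C([O-])(COC(C)=O)C(=O)OCC)[C@H](O[Si](CC)(CC)CC)C\C(C)=C/CC[C@]2(C)O[C@@H]21 | intermediate (not isolated)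
25 | C11 tertiary acetate of the aldol adduct (C7/C11 epimers) | O=C1C(C(OC(C)=O)(COC(C)=O)C(=O)OCC)[C@H](O[Si](CC)(CC)CC)C\C(C)=C/CC[C@]2(C)O[C@@H]21 | intermediate
26 | (Z)-C7=C11 alkylidene keto ester, CO2Et cis to C6=O | O=C1/C(=C(/COC(C)=O)C(=O)OCC)[C@H](O[Si](CC)(CC)CC)C\C(C)=C/CC[C@]2(C)O[C@@H]21 | intermediate
27 | (6R)-C6 hydroxy ester from 26 | O[C@@H]1/C(=C(/COC(C)=O)C(=O)OCC)[C@H](O[Si](CC)(CC)CC)C\C(C)=C/CC[C@]2(C)O[C@@H]21 | intermediate (not isolated)
28 | 13-acetoxy-4,5-epoxy-8-(triethylsilyloxy)germacra-1(10)Z,7(11)-dien-12,6-olide | CC[Si](CC)(CC)O[C@@H]1C\C(C)=C/CC[C@]2(C)O[C@@H]2[C@@H]2OC(=O)C(COC(C)=O)=C21 | intermediate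
29 | 13-acetoxy-4,5-epoxy-8-hydroxygermacra-1(10)Z,7(11)-dien-12,6-olide | O[C@@H]1C\C(C)=C/CC[C@]2(C)O[C@@H]2[C@@H]2OC(=O)C(COC(C)=O)=C21 | intermediate
30 | 13-acetoxy-1,10:4,5-diepoxy-8-hydroxygermacr-7(11)-en-12,6-olide | O[C@@H]1C[C@]2(C)O[C@@H]2CC[C@]2(C)O[C@@H]2[C@@H]2OC(=O)C(COC(C)=O)=C21 | intermediate
31 | CNP0212980.1, (1R,4S,5R,6R,8R,10S)-13-acetoxy-1,10:4,5-diepoxy-8-(methacryloyloxy)germacr-7(11)-en-12,6-olide | C=C(C)C(=O)O[C@@H]1C[C@]2(C)O[C@@H]2CC[C@]2(C)O[C@@H]2[C@@H]2OC(=O)C(COC(C)=O)=C21 | target

**Step count:** 21 steps in total; longest linear sequence 20 steps (steps 1–14 and 16–21; step 15 is a one-step branch).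

**Steps most likely to fail**

1. Step 17 (and with it the ring closure of step 18). The elimination may give the alkylidene with the ester trans to C6, or base may scramble C8 through the γ-position of the new enoate, so that lactonization does not occur. Fallback: close the lactone before the C7=C11 bond is made. Starting from 21, the aldol with 23 is quenched with AcOH at −78 °C to give the tertiary alcohol F1. Zn(BH4)2 then reduces C6 to the dihydroxy ester F2, which lactonizes (PPTS) to the α-hydroxy-γ-lactone F3, in which the ring already decides which carbon is the carbonyl. Dehydration of the tertiary alcohol toward C7–H (Burgess reagent for the isomer with C7–H syn to C11–OH, SOCl2/pyridine for the anti isomer) gives 28, where the route is rejoined.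

2. Step 5. Hydrogen bonding to the pseudoaxial hydroxyl may not override steric approach, so that the peroxide bridge forms on both faces and the configurational purity of C4/C5 is lost. Fallback: steric control on the mirror-image carbinol. Starting from 5, reduction with (S)-Me-CBS gives the (R)-dienol F4, and TBSOTf/2,6-lutidine gives the silyl ether F5. Singlet oxygen then adds anti to the pseudoaxial silyloxy group to give the endoperoxide F6, and Co(TPP) gives the syn-bis-epoxide F7. TBAF gives the alcohol F8, the C10 epimer of 8, and Dess–Martin oxidation gives 9, where the route is rejoined.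

3. Step 20. The ten-membered ring may present the other face of C1=C10 to the vanadium-bound peroxide, or delivery may be unselective. Fallback: reagent control in place of hydroxyl direction. Starting from 29, acylation as in step 21 gives the methacrylate F9. Shi epoxidation (the fructose-derived ketone enantiomer matched to the required face, Oxone, buffered MeCN/dimethoxymethane/H2O, 0 °C) then epoxidizes only the electron-rich C1=C10 bond and gives 31 directly.

**Further compounds**
F1 | step 17 | aldol adduct of 21 and 23 with free C11–OH (C7/C11 epimers) | O=C1C(C(O)(COC(C)=O)C(=O)OCC)[C@H](O[Si](CC)(CC)CC)C\C(C)=C/CC[C@]2(C)O[C@@H]21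
F2 | step 17 | (6R)-C6,C11-dihydroxy ester (not isolated) | O[C@@H]1C(C(O)(COC(C)=O)C(=O)OCC)[C@H](O[Si](CC)(CC)CC)C\C(C)=C/CC[C@]2(C)O[C@@H]21
F3 | step 17 | 11-hydroxy-12,6-olide (saturated C7–C11; C7/C11 epimers) | CC[Si](CC)(CC)O[C@@H]1C\C(C)=C/CC[C@]2(C)O[C@@H]2[C@@H]2OC(=O)C(O)(COC(C)=O)C21
F4 | step 5 | (R)-6-methyl-1,2,3,4,7,8-hexahydronaphthalen-1-ol | O[C@@H]1CCCC2=C1CCC(C)=C2
F5 | step 5 | tert-butyldimethylsilyl ether of F4 | CC(C)(C)[Si](C)(C)O[C@@H]1CCCC2=C1CCC(C)=C2
F6 | step 5 | endoperoxide with O–O anti to OTBS | CC(C)(C)[Si](C)(C)O[C@@H]1CCCC2=C[C@@]3(C)OO[C@@]12CC3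
F7 | step 5 | syn-bis-epoxide anti to OTBS | CC(C)(C)[Si](C)(C)O[C@@H]1CCC[C@@]23O[C@@]12CC[C@]1(C)O[C@@H]13
F8 | step 5 | C10 epimer of 8 | O[C@@H]1CCC[C@@]23O[C@@]12CC[C@]1(C)O[C@@H]13
F9 | step 20 | 8-O-methacrylate of 29 (C1=C10 olefin) | C=C(C)C(=O)O[C@@H]1C\C(C)=C/CC[C@]2(C)O[C@@H]2[C@@H]2OC(=O)C(COC(C)=O)=C21
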